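- The trap is to read the bigger X signal as the better flask. We have to choose the next charges by percent of the Z charged, so we need that percent as a function of the charge.

| flask | Z | G | remark | time |
|---|---|---|---|---|
| elm | 0.040 M | 0.050 M | run made earlier |  |
| birch | 0.55 M | 0.050 M | run made earlier |  |
| eta | 0.15 M | 0.0500 M |  | 4.0 h |
| alpha | 0.060 M | 0.0500 M |  | 4.0 h |
| zeta | 0.20 M | 0.0500 M |  | 4.0 h |
| gamma | 0.030 M | 0.0500 M |  | 4.0 h |
| beta | 0.40 M | 0.0500 M |  | 4.0 h |
| delta | 0.10 M | 0.0500 M |  | 4.0 h |

- elm (time / h: X / %, Z / %): 0.250: 9, 65; 0.833: 20, 33; 1.33: 23, 24; 2.00: 27, 13; 3.00: 29, 7; 4.00: 26, 7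
- birch (time / h: X / %, Z / %): 0.667: 6, 5; 1.33: 2, 4; 2.00: 6, 0; 2.50: 4, 4; 3.00: 4, 3; 4.00: 5, 4

(each reading ± 2 percentage points)

- what was read earlier has a scatter of 2 percentage points, one standard deviation

1. the flasks put in order of amount of X, in percent of the Z charged, best first, at 4.0 h (eta / alpha / zeta / gamma / beta / delta)
2. the same order at 15 h (eta / alpha / zeta / gamma / beta / delta)
3. the amount of X, in percent of the Z charged of the flask you put first, at 4.0 h
4. the amount of X, in percent of the Z charged of the flask you put last, at 4.0 h

- We take X as the mean of the last two elm readings, 27.5%, and the mean of all birch readings, 4.50%. Read as concentrations, birch shows more X than elm, 0.0248 M against 0.0110 M, yet its percent of the Z charged is lower.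
- Z goes faster at the higher charge: read as first-order, birch gives 4.49 h⁻¹ and elm 1.33 h⁻¹. So we let the selectivity, the share of Z that reaches X, fall with charge, and we assume that the reciprocal of the percent is a straight line in c(Z) at the start.
- Through our two points that line has slope 36.4 L mol⁻¹ and a low-charge limit of 45.9%, which gives 0.0598 M. This is the halving charge, the charge of Z at which the percent of X stands at half its low-charge limit.
- Our reckoning puts gamma at 30.6% and beta at 5.97%, so for percent we would charge toward gamma.
- We would not plan on a longer time: at 4.00 h, Z reads 7% in elm and 4% in birch. At elm's share of spent Z reaching X, the Z left in elm is worth 2.1 percentage points of X, less than the 2.5 points we reckon between eta and zeta, so we expect the same order at 15 h.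
- The forecast, from its own fit, gives gamma > alpha > delta > eta > zeta > beta at 4.0 h and gamma > alpha > delta > eta > zeta > beta at 15 h, with 30% first and 6% last. Its ground is this: as the charge of Z rises, “percent yield falls steadily”.
- The flasks give gamma > alpha > delta > eta > zeta > beta at 4.0 h and gamma > alpha > delta > eta > zeta > beta at 15 h, with gamma at 33.1% and beta at 7.45% at 4.0 h.

    G → L (k = 0.400 h⁻¹)
    Z → E (k = 0.230 h⁻¹)
    Z + G → X (k = 11.0 L mol⁻¹ h⁻¹)
    2 Z → Q (k = 14.0 L mol⁻¹ h⁻¹)

- Beta was charged at 6.69 halving charges, and at 4.00 h its Q stands at 85.0% of the Z charged, each Q counted as two Z. We carry beta's X to its neighbour, the same flask with 0.10 M of Z, by multiplying by one plus beta's charge over the halving charge, then dividing by one plus the neighbour's charge over the halving charge. This gives 21.4%, and the neighbour stands at 19.1%.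

The earlier runs and the new flask were computed for substances that don't exist, noise included.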